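The isocoumarin is cut at C4a–C4 and O2–C3, so that ring C is added last to a diaryl ether benzoic acid. The step exploits the carboxyl carbon C1 on C8a of ring A: its ortho carbon C8 carries the ring B aryloxy group, leaving C4a–H as the only ortho C–H, while the ring B carboxyl at C5′ has none. One rhodium-catalysed annulation with a hexanoyl-derived sulfoxonium ylide therefore forges both bonds and installs the C3 pentyl chain. The precursor is a 2-aryloxy-4-methoxybenzoic acid whose ring B is a dimethyl ether and benzyl ester, chosen so that a single BBr3 treatment afterwards frees every masked group.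

Key step: step 9

Locants: isocoumarin numbering C1–C8a for ring C (pyranone) and ring A (benzo ring); ring B is primed, from the ether carbon C1′ through C2′(O), C3′(H), C4′(O), C5′(carboxyl) to C6′(pentyl).

Remark on the chemistry: the ring B carboxyl is carried as a benzyl ester because a methyl ester flanked by C4′–O and C6′-pentyl would need a separate, forcing hydrolysis that endangers the lactone and the easily decarboxylated acid. The target has no stereocentre; intermediate 7 is racemic.

Step 1
Reactants: 1 olivetol (5-pentylbenzene-1,3-diol)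
Product: 2 1,3-dimethoxy-5-pentylbenzene
Conditions: MeI, K2CO3, acetone, reflux
Reagents that add atoms: iodomethane (CI)
Why: Williamson etherification of both phenols, with no other reactive group present.

Step 2
Reactants: 2 1,3-dimethoxy-5-pentylbenzene
Product: 4 2,4-dimethoxy-6-pentylbenzaldehyde, via iminium chloride 3 (not isolated)
Conditions: POCl3, DMF, 0 → 70 °C; then ice-water
Reagents that add atoms: N,N-dimethylformamide (CN(C)C=O); water (O)
Why: Vilsmeier–Haack formylation should occur para to one methoxy group and ortho to the other, next to the pentyl chain, rather than at the carbon crowded between both methoxy groups, and the iminium salt is hydrolysed on work-up.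

Step 3
Reactants: 4 2,4-dimethoxy-6-pentylbenzaldehyde
Product: 5 2,4-dimethoxy-6-pentylbenzoic acid
Conditions: NaClO2, NaH2PO4, 2-methylbut-2-ene, t-BuOH/H2O, rt
Reagents that add atoms: sodium chlorite ([Na+].[O-]Cl=O)
Why: Pinnick oxidation converts the aldehyde to the acid while the excess alkene traps hypochlorous acid before it can chlorinate the electron-rich ring.

Step 4
Reactants: 5 2,4-dimethoxy-6-pentylbenzoic acid
Product: 6 benzyl 2,4-dimethoxy-6-pentylbenzoate
Conditions: BnBr, K2CO3, DMF, rt
Reagents that add atoms: benzyl bromide (BrCc1ccccc1)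
Why: SN2 O-alkylation of the carboxylate forms the ester at the benzylic carbon and so is indifferent to the steric shielding of the carbonyl group.

Step 5
Reactants: 6 benzyl 2,4-dimethoxy-6-pentylbenzoate
Product: 8 benzyl 3-formyl-4,6-dimethoxy-2-pentylbenzoate, via α-chloro ether 7 (not isolated)
Conditions: Cl2CHOMe, AgOTf, CH2Cl2, −78 → 0 °C; then H2O
Reagents that add atoms: dichloromethyl methyl ether (COC(Cl)Cl); water (O)
Why: Rieche formylation in its mild AgOTf-promoted form, which spares the benzyl ester, should substitute the free carbon between the pentyl-bearing and a methoxy-bearing carbon (para to the other methoxy group) in preference to the carbon flanked by two methoxy groups, as halogenation and formylation of 6-alkyl-2,4-dimethoxybenzoates generally do.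

Step 6
Reactants: 8 benzyl 3-formyl-4,6-dimethoxy-2-pentylbenzoate
Product: 10 benzyl 3-hydroxy-4,6-dimethoxy-2-pentylbenzoate, via aryl formate 9 (not isolated)
Conditions: mCPBA, CH2Cl2, 0 °C → rt; then Et3N, MeOH, rt
Reagents that add atoms: 3-chloroperoxybenzoic acid (O=C(OO)c1cccc(Cl)c1)
Why: Baeyer–Villiger (Dakin-type) oxidation, in which the aryl group activated by ortho and para methoxy groups migrates to oxygen, followed by mild methanolysis of the formate that leaves the hindered benzyl ester untouched.

Step 7
Reactants: 10 benzyl 3-hydroxy-4,6-dimethoxy-2-pentylbenzoate; 11 2-bromo-4-methoxybenzoic acid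
Product: 12 2-{3-[(benzyloxy)carbonyl]-4,6-dimethoxy-2-pentylphenoxy}-4-methoxybenzoic acid
Conditions: CuI (20 mol %), Cs2CO3, DMF, 90 °C; then 1 M HCl
Reagents that add atoms: none
Why: Ullmann diaryl ether synthesis assisted by the ortho carboxylate, which binds copper next to the C–Br bond and lets the coupling run at a temperature the benzyl ester tolerates while delivering the free acid directly.

Step 8
Reactants: 13 hexanoyl chloride; 14 trimethylsulfoxonium iodide
Product: 16 dimethylsulfoxonium 2-oxoheptylide [1-(dimethyl-oxo-λ6-sulfanylidene)heptan-2-one], via dimethylsulfoxonium methylide 15 (not isolated)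
Conditions: 14 (3 equiv), KOt-Bu (3 equiv), THF, reflux; then 13 (1 equiv), 0 °C → rt
Reagents that add atoms: none
Why: C-acylation of the Corey–Chaykovsky methylide by the acid chloride, after which a second equivalent of methylide deprotonates the acylsulfoxonium salt to the stabilised ylide.

Step 9
Reactants: 12 2-{3-[(benzyloxy)carbonyl]-4,6-dimethoxy-2-pentylphenoxy}-4-methoxybenzoic acid; 16 dimethylsulfoxonium 2-oxoheptylide
Product: 18 benzyl 4,6-dimethoxy-3-[(6-methoxy-1-oxo-3-pentyl-1H-isochromen-8-yl)oxy]-2-pentylbenzoate, via keto acid 17 (not isolated)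
Conditions: [RhCl2(C5Me5)]2 (4 mol %), AgSbF6 (16 mol %), NaOAc (1 equiv), 16 (1.5 equiv), ClCH2CH2Cl, 100 °C
Reagents that add atoms: none
Why: The cationic trivalent rhodium carboxylate formed from 12 should cleave C4a–H by concerted metalation–deprotonation to a five-membered rhodacycle; ylide 16 then binds through carbon, expels dimethyl sulfoxide to give a rhodium carbene, and 1,1-migratory insertion makes C4a–C4 before protonolysis releases keto acid 17. The carboxyl oxygen of 17 adds to the ketone (6-exo-trig) and water is lost, forming O2–C3 and closing ring C as the pyranone. The closest known reaction type is the annulation of benzoic acids with α-acyl sulfoxonium ylides or diazo ketones to 3-substituted isocoumarins under [RhCl2(C5Me5)]2 catalysis. No stereocentre is formed. The step needs site selectivity, which the substrate secures because C8 is blocked by the aryloxy group, so C4a–H is the only C–H ortho to the directing carboxylate, and because the ring B ester at C5′ is flanked by C4′–OMe and C6′-pentyl and has no ortho C–H. Chemoselectivity should hold because the methyl ethers, benzyl ester and diaryl ether offer the carbene no reactive site under acetate buffering.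

Step 10
Reactants: 18 benzyl 4,6-dimethoxy-3-[(6-methoxy-1-oxo-3-pentyl-1H-isochromen-8-yl)oxy]-2-pentylbenzoate
Product: 19 4,6-dihydroxy-3-[(6-hydroxy-1-oxo-3-pentyl-1H-isochromen-8-yl)oxy]-2-pentylbenzoic acid (CNP0439913.0)
Conditions: BBr3 (10 equiv), C6HMe5 (3 equiv), CH2Cl2, −78 → 0 °C; then H2O, 0 °C
Reagents that add atoms: none
Why: Lewis-acid dealkylation in which BBr3 cleaves the three aryl methyl ethers and the benzyl ester at their alkyl–oxygen bonds, pentamethylbenzene captures the benzyl cation by Friedel–Crafts alkylation before it can attack the phenols, the enol lactone and diaryl ether have no cleavable alkyl–oxygen bond, and cold aqueous hydrolysis of the boron esters should avoid decarboxylation.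

Compound list

1 | olivetol (5-pentylbenzene-1,3-diol) | CCCCCc1cc(O)cc(O)c1 | starting material
2 | 1,3-dimethoxy-5-pentylbenzene | CCCCCc1cc(OC)cc(OC)c1 | intermediate
3 | N-[(2,4-dimethoxy-6-pentylphenyl)methylidene]-N-methylmethanaminium chloride (not isolated) | CCCCCc1cc(OC)cc(OC)c1C=[N+](C)C.[Cl-] | intermediate
4 | 2,4-dimethoxy-6-pentylbenzaldehyde | CCCCCc1cc(OC)cc(OC)c1C=O | intermediate
5 | 2,4-dimethoxy-6-pentylbenzoic acid | CCCCCc1cc(OC)cc(OC)c1C(=O)O | intermediate
6 | benzyl 2,4-dimethoxy-6-pentylbenzoate | CCCCCc1cc(OC)cc(OC)c1C(=O)OCc1ccccc1 | intermediate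
7 | benzyl 3-[chloro(methoxy)methyl]-4,6-dimethoxy-2-pentylbenzoate (racemic, not isolated) | CCCCCc1c(C(Cl)OC)c(OC)cc(OC)c1C(=O)OCc1ccccc1 | intermediate
8 | benzyl 3-formyl-4,6-dimethoxy-2-pentylbenzoate | CCCCCc1c(C=O)c(OC)cc(OC)c1C(=O)OCc1ccccc1 | intermediate
9 | benzyl 3-(formyloxy)-4,6-dimethoxy-2-pentylbenzoate (not isolated) | CCCCCc1c(OC=O)c(OC)cc(OC)c1C(=O)OCc1ccccc1 | intermediate
10 | benzyl 3-hydroxy-4,6-dimethoxy-2-pentylbenzoate | CCCCCc1c(O)c(OC)cc(OC)c1C(=O)OCc1ccccc1 | intermediate
11 | 2-bromo-4-methoxybenzoic acid | COc1ccc(C(=O)O)c(Br)c1 | starting material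
12 | 2-{3-[(benzyloxy)carbonyl]-4,6-dimethoxy-2-pentylphenoxy}-4-methoxybenzoic acid | CCCCCc1c(Oc2cc(OC)ccc2C(=O)O)c(OC)cc(OC)c1C(=O)OCc1ccccc1 | intermediate
13 | hexanoyl chloride | CCCCCC(=O)Cl | starting material
14 | trimethylsulfoxonium iodide | C[S+](C)(C)=O.[I-] | starting material
15 | dimethylsulfoxonium methylide (not isolated) | C=S(C)(C)=O | intermediate
16 | dimethylsulfoxonium 2-oxoheptylide [1-(dimethyl-oxo-λ6-sulfanylidene)heptan-2-one] | CCCCCC(=O)C=S(C)(C)=O | intermediate
17 | 2-{3-[(benzyloxy)carbonyl]-4,6-dimethoxy-2-pentylphenoxy}-4-methoxy-6-(2-oxoheptyl)benzoic acid (not isolated) | CCCCCC(=O)Cc1cc(OC)cc(Oc2c(OC)cc(OC)c(C(=O)OCc3ccccc3)c2CCCCC)c1C(=O)O | intermediate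
18 | benzyl 4,6-dimethoxy-3-[(6-methoxy-1-oxo-3-pentyl-1H-isochromen-8-yl)oxy]-2-pentylbenzoate | CCCCCc1cc2cc(OC)cc(Oc3c(OC)cc(OC)c(C(=O)OCc4ccccc4)c3CCCCC)c2c(=O)o1 | intermediate
19 | 4,6-dihydroxy-3-[(6-hydroxy-1-oxo-3-pentyl-1H-isochromen-8-yl)oxy]-2-pentylbenzoic acid | CCCCCc1cc2cc(O)cc(Oc3c(O)cc(O)c(C(=O)O)c3CCCCC)c2c(=O)o1 | target

Total step count: 10. Longest linear sequence: 9 steps (steps 1–7, 9 and 10, from olivetol 1); step 8 is a one-step side branch.

Steps most likely to fail

Step 9. The bulky aryloxy group at C8 may twist the carboxylate so that C4a–H metalation is slow. The carbene would then be consumed by O–H insertion into the acid or by self-condensation. The fallback replaces C–H activation by a halogen handle. It sets out from 10 and returns at 18. 3,5-Dibromoanisole is deprotonated between the bromines (LiN(i-Pr)2, THF, −78 °C) and quenched with CO2 to give 2,6-dibromo-4-methoxybenzoic acid F1. F1 (in excess) is coupled with 10 under the conditions of step 7 to give 2-bromo-6-{3-[(benzyloxy)carbonyl]-4,6-dimethoxy-2-pentylphenoxy}-4-methoxybenzoic acid F2. F2 is then treated with hept-1-yne, Pd(PPh3)4, ZnCl2 and Et3N in DMF at 100 °C. This Sonogashira-type coupling is followed by 6-endo-dig lactonisation of the carboxylate onto the alkyne and should give 18.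

Step 7. The phenoxide of 10 is shielded by methoxy and pentyl groups, so C–O bond formation at copper may be slow. Protodebromination of 11, or debenzylation of the ester by phenoxide, could then take over. The fallback uses nucleophilic aromatic substitution and sets out from 10, returning at 12. 10 is heated with 2-fluoro-4-methoxybenzaldehyde and K2CO3 in DMF at 110 °C, where the ortho formyl group activates fluoride displacement. This should give benzyl 3-(2-formyl-5-methoxyphenoxy)-4,6-dimethoxy-2-pentylbenzoate F3. Pinnick oxidation (NaClO2, NaH2PO4, 2-methylbut-2-ene) of F3 then gives 12.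

Step 5. Substitution may occur at the other free ring carbon, between the two methoxy groups, or stall on the ester-deactivated ring. The fallback fixes the position through a symmetric intermediate and sets out from 2, returning at 10. 2 is dibrominated (NBS, 2.1 equiv, MeCN) at both carbons flanking the pentyl chain to give 2,4-dibromo-1,5-dimethoxy-3-pentylbenzene F4, in which the two bromines are equivalent. Single bromine–lithium exchange (n-BuLi, 1 equiv, THF, −78 °C) and CO2 quench give 3-bromo-4,6-dimethoxy-2-pentylbenzoic acid F5. Benzylation as in step 4 gives benzyl 3-bromo-4,6-dimethoxy-2-pentylbenzoate F6. Palladium-catalysed hydroxylation of the C–Br bond (Pd2(dba)3, t-BuXPhos, KOH, dioxane/H2O, 100 °C) should then give 10, the doubly ortho-substituted ester resisting saponification.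

Further compounds

F1 | step 9 | 2,6-dibromo-4-methoxybenzoic acid | COc1cc(Br)c(C(=O)O)c(Br)c1
F2 | step 9 | 2-bromo-6-{3-[(benzyloxy)carbonyl]-4,6-dimethoxy-2-pentylphenoxy}-4-methoxybenzoic acid | CCCCCc1c(Oc2cc(OC)cc(Br)c2C(=O)O)c(OC)cc(OC)c1C(=O)OCc1ccccc1
F3 | step 7 | benzyl 3-(2-formyl-5-methoxyphenoxy)-4,6-dimethoxy-2-pentylbenzoate | CCCCCc1c(Oc2cc(OC)ccc2C=O)c(OC)cc(OC)c1C(=O)OCc1ccccc1
F4 | step 5 | 2,4-dibromo-1,5-dimethoxy-3-pentylbenzene | CCCCCc1c(Br)c(OC)cc(OC)c1Br
F5 | step 5 | 3-bromo-4,6-dimethoxy-2-pentylbenzoic acid | CCCCCc1c(Br)c(OC)cc(OC)c1C(=O)O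
F6 | step 5 | benzyl 3-bromo-4,6-dimethoxy-2-pentylbenzoate | CCCCCc1c(Br)c(OC)cc(OC)c1C(=O)OCc1ccccc1
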